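## Structural features

The target 18 is a 2,2-dimethyl-2H-chromene: benzene ring A is fused through C4a and C8a to 2H-pyran ring B, which holds O1, the dimethyl-bearing C2 and the C3=C4 alkene. Ring A carries four different groups in a fixed order: O1 on C8a, C4 on C4a, a saturated two-carbon chain on C5 ending in para-hydroxyphenyl ring C, and a 3-methylbut-2-enyl (prenyl) ether on C7. C6 and C8 carry hydrogen. There is no stereocentre and no stereogenic double bond, so the problem is one of regiochemistry and chemoselectivity only. The fragile groups are the prenyl aryl ether (ionised by acids and soft metals, an ene partner for electrophiles), the styrene-like C3=C4 alkene (acid, oxidants, hydrogenation) and the free phenol of ring C. The real difficulty is to place the carbon arm on C5, beside the ring fusion, while telling apart the two meta oxygens of ring A, and to make the CH2–CH2 link without hydrogenation. The key step uses the ortho relationship of O1 on C8a and C4 on C4a: an aryne spanning C4a and C8a can take both atoms from the carbonyl group of one enal, whose remaining carbons become C3 and C2. A chlorine on C5 steers that addition and then serves as the handle for the arm.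

## Logic of the disconnections

18 ⇒ 17. The O–Si bond of a silyl ether on ring C is cut. A free phenol would consume borane and base in the preceding coupling, so it is carried masked. The forward step must be neutral to the C3=C4 alkene and the prenyl ether, which fluoride is.

17 ⇒ 14 + 15 (through 16). The C5–CH2 bond is cut. It is the only C–C bond joining the two halves, and cutting it leaves a chloroarene and a purchasable styrene. Hydroboration of 15 supplies the saturated link, so no hydrogenation is needed in the presence of the two alkenes of 14. The forward step needs oxidative addition into an aryl chloride flanked by C4a, and no B–H may remain when 14 is added.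

14 ⇒ 9 + 10 (through 11, 12, 13). The bonds C8a–O1, C4a–C4 and O1–C2 are cut. Ring B then comes from 10 in one operation under near-neutral fluoride conditions, with the prenyl ether already in place. The forward step needs one sense of addition to an unsymmetrical aryne, secured by the C5 chlorine, and suppression of ene reactions, secured by an excess of 10.

9 ⇒ 7 + 8. The O–CH2 bond of the prenyl ether is cut. The prenyl alkene would not survive electrophilic halogenation or BCl3, so it is attached last before the key step. Because 7 has a single free hydroxyl, no regiochemical question arises. The base must be too weak to trigger the silyl triflate.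

7 ⇒ 6. The O–benzyl bond is cut. The C7 oxygen must stay masked through halogenation, lithiation and triflation, and a benzyl ether survives all three. Debenzylation is placed after triflation so that the silicon-bearing carbon is deactivated by the neighbouring triflate and is meta to the ether oxygen, and so that a hydroquinone with two free hydroxyls is never formed. The cleavage must spare C–Cl, C–Si and the triflate, which excludes hydrogenolysis.

6 ⇒ 3 (through 4 and 5). The C–Si and O–S bonds are cut. Silicon is delivered from oxygen to the carbon that bore bromine, which fixes the ortho relationship of silyl group and triflate. Either placement of the two groups on C4a and C8a would release the same aryne; this one maps onto a 2,6-dihalophenol. The chlorine is meta to the lithiated carbon, so LiCl cannot be eliminated.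

3 ⇒ 2. The C–Br bond is cut. The one remaining position ortho to the hydroxyl is the most activated site, so the bromine that later marks the silicon position can be placed there directly. The forward step must avoid the positions flanking the benzyl ether.

2 ⇒ 1. The C–Cl bond is cut, leading to a purchasable hydroquinone monoether whose free hydroxyl directs chlorination to its ortho position. The forward step must stop at monochlorination.

## Other disconnections considered

Alternative 1: The cut removes the C5–CH2 and C4a–C4 bonds at once. In the forward sense 1-iodo-2,4-bis(methoxymethoxy)benzene A1, 4-(triisopropylsilyloxy)phenethyl bromide A2 and 2-methylbut-3-en-2-ol A3 would combine under Pd(OAc)2, a furylphosphine, norbornene and Cs2CO3. Ortho C–H alkylation followed by ipso Heck termination would give the styrenyl carbinol A4, with no ring closed.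
- In its favour: three components meet in one step, no halogen handle has to be carried, and the ortho oxygen next to iodine blocks double alkylation.
- Against it here: A2 can eliminate to a styrene under hot carbonate, and that styrene would compete as Heck acceptor. The relay between divalent and tetravalent palladium has more off-cycle exits than a fluoride-triggered aryne. Ring B would still have to be closed from A4 under acid, which needs E-to-Z isomerisation through an allyl cation on a very electron-rich resorcinol, and prenylation and desilylation follow.
- Comparison: on convergence and probably on step count this plan is the equal or the better of the chosen one. The chosen plan is more secure in forming ring B, because the pyran closes pericyclically at near-neutral pH with the prenyl ether in place.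

Alternative 2: The cut opens ring A at C4a–C5 and C8–C8a. In the forward sense dimethyl malonate A6 would add to the β-carbon of (E)-6-[4-(benzyloxy)phenyl]hex-3-en-2-one A5 under NaOMe, and the methyl ketone enolate would then close onto an ester to give the cyclohexanedione ester A7.
- In its favour: cheap reagents and classical carbonyl chemistry. Every substituent of ring A is placed by construction, so nothing depends on aryne polarisation; on regiochemical certainty it is the equal or the better of the chosen plan. After aromatisation the hydroxyl chelated to the ester would be easy to tell from the other.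
- Against it here: A7 is at the wrong oxidation level and must be dehydrogenated. The ester carbon must be reduced and extended by C3 and C2 before ring B can close. A benzyl ether on ring C could not be removed by hydrogenolysis at the end without touching the alkenes.
- Comparison: mechanistically the safest of the four, but clearly longer than the chosen eight steps, with ring B still unbuilt after the key step.

Alternative 3: The cut removes C6–C5 and C8a–C4a and then O1–C2. In the forward sense 1-methoxy-1,3-bis(trimethylsilyloxy)buta-1,3-diene A8 would add to 2-methyl-8-[4-(triisopropylsilyloxy)phenyl]oct-2-en-5-yn-4-one A9 in hot toluene. Loss of methanol and silyl groups would aromatise ring A, and the C8a phenol would add to the enone to give chromanone A10.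
- In its favour: ring A with all four substituents and ring B form in one pot, with regiochemistry set by the polarity of both partners. The C7 hydroxyl emerges free and alone, so no protecting-group exchange is needed on ring A; on that point it is better than the chosen plan.
- Against it here: ring B arrives as a 4-ketone, so reduction and dehydration are needed to reach the C3=C4 alkene, and the dehydration needs acid that a prenyl ether tolerates poorly. A8 is moisture-sensitive and must be made fresh. A9 needs several steps and has a second electrophilic site.
- Comparison: structurally elegant and equal in regiocontrol, but ring B is formed at the wrong oxidation level. The overall count should be equal to or somewhat above that of the chosen plan.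

Key step: step 6

Remark on the chemistry: 18 has no stereocentre; 12 is racemic and transient, and its stereocentre is lost on ring opening. In 9 the triflate sits on the future C4a and the silyl group on the future C8a, which is consistent with the chlorine on C5 next to C4a.

## Route

Step 1
Reactants: 1 4-(benzyloxy)phenol
Product: 2 4-(benzyloxy)-2-chlorophenol
Conditions: SO2Cl2 (1.0 equiv), iBu2NH (cat.), toluene, 0 °C to rt
Reagents that add atoms: sulfuryl chloride, ClS(Cl)(=O)=O
Why: Electrophilic aromatic chlorination; the free hydroxyl is the strongest activator, its para position is blocked, and amine-mediated delivery places chlorine ortho to it, while one equivalent limits dichlorination.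

Step 2
Reactants: 2 4-(benzyloxy)-2-chlorophenol
Product: 3 4-(benzyloxy)-2-bromo-6-chlorophenol
Conditions: NBS (1.0 equiv), iPr2NH (cat.), CH2Cl2, 0 °C
Reagents that add atoms: N-bromosuccinimide, O=C1CCC(=O)N1Br
Why: Amine-catalysed ortho-bromination of a phenol; the single remaining position ortho to the hydroxyl is the most activated site and should be taken in preference to the positions flanking the benzyl ether.

Step 3
Reactants: 3 4-(benzyloxy)-2-bromo-6-chlorophenol
Product: 6 4-(benzyloxy)-2-chloro-6-(trimethylsilyl)phenyl trifluoromethanesulfonate, via aryl trimethylsilyl ether 4 (not isolated), via lithium 2-silylphenoxide 5 (not isolated)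
Conditions: HMDS, THF, 65 °C, then evaporation; n-BuLi, THF, −78 °C; Tf2O, −78 to 0 °C
Reagents that add atoms: hexamethyldisilazane, C[Si](C)(C)N[Si](C)(C)C; trifluoromethanesulfonic anhydride, O=S(=O)(OS(=O)(=O)C(F)(F)F)C(F)(F)F
Why: O-silylation, bromine–lithium exchange and anionic 1,3 O-to-C silyl shift (retro-Brook rearrangement), then O-triflation of the hindered phenoxide, the standard one-pot entry to ortho-silylaryl triflates; the chlorine is meta to the aryllithium, so no LiCl elimination is possible, and the benzyl ether is inert to n-BuLi at −78 °C.

Step 4
Reactants: 6 4-(benzyloxy)-2-chloro-6-(trimethylsilyl)phenyl trifluoromethanesulfonate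
Product: 7 2-chloro-4-hydroxy-6-(trimethylsilyl)phenyl trifluoromethanesulfonate
Conditions: BCl3, C6HMe5, CH2Cl2, −78 °C; MeOH quench
Reagents that add atoms: none
Why: Lewis-acid debenzylation of an aryl benzyl ether with pentamethylbenzene as a non-basic trap for the benzyl cation; at −78 °C the C–Si bond, meta to the ether oxygen and deactivated by the ortho triflate, should resist ipso attack, and the aryl chloride and triflate are inert.

Step 5
Reactants: 7 2-chloro-4-hydroxy-6-(trimethylsilyl)phenyl trifluoromethanesulfonate; 8 1-bromo-3-methylbut-2-ene
Product: 9 2-chloro-4-(3-methylbut-2-enyloxy)-6-(trimethylsilyl)phenyl trifluoromethanesulfonate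
Conditions: K2CO3, acetone, rt
Reagents that add atoms: none
Why: Williamson etherification of the only free phenol with a reactive allylic bromide; without fluoride or a crown ether, K2CO3 in acetone at room temperature should leave the silyl triflate untouched.

Step 6
Reactants: 9 2-chloro-4-(3-methylbut-2-enyloxy)-6-(trimethylsilyl)phenyl trifluoromethanesulfonate; 10 3-methylbut-2-enal
Product: 14 5-chloro-2,2-dimethyl-7-(3-methylbut-2-enyloxy)-2H-chromene, via aryne 11 (not isolated), via benzoxete 12 (not isolated), via ortho-quinone methide 13 (not isolated)
Conditions: CsF, MeCN, rt to 50 °C, 10 in excess (5 equiv), slow addition of 9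
Reagents that add atoms: none
Why: Fluoride attacks silicon in 9 and triflate leaves, giving aryne 11 with the triple bond between C4a and C8a. The carbonyl oxygen of 10 adds to C8a and the aryl anion formed at C4a closes onto the carbonyl carbon, a formal [2+2] addition that gives benzoxete 12 (bonds C8a–O1 and C4a–C4). Thermal 4π opening of 12 gives ortho-quinone methide 13, and a thermally allowed disrotatory oxa-6π electrocyclisation joins O1 to the dimethyl-bearing C2, closing ring B as a six-membered 2H-pyran and restoring the aromaticity of ring A. The closest known reaction type is the fluoride-induced annulation of arynes with α,β-unsaturated aldehydes to 2H-chromenes. The regioselectivity needed is secured by the chlorine on C5: its inductive pull makes C8a, meta to chlorine, the electrophilic terminus and stabilises the charge developing at C4a, while the C7 ether, meta to C8a and para to C4a, has little say. The chlorine also pushes the propenyl arm of 13 to the carbonyl side, the geometry required for closure. Chemoselectivity over ene reaction of 11 with prenyl alkenes and over capture of 13 by a second aryne is secured by slow addition of 9 to an excess of 10. No stereocentre remains in 14, since C2 carries two methyl groups and the stereocentre of racemic 12 is lost on ring opening.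

Step 7
Reactants: 14 5-chloro-2,2-dimethyl-7-(3-methylbut-2-enyloxy)-2H-chromene; 15 4-(tert-butyldimethylsilyloxy)styrene
Product: 17 tert-butyl(4-{2-[2,2-dimethyl-7-(3-methylbut-2-enyloxy)-2H-chromen-5-yl]ethyl}phenoxy)dimethylsilane, via alkylborane 16 (not isolated)
Conditions: 15 (slight excess over borane), 9-BBN, THF, 0 °C to rt; then 14, Pd(OAc)2, SPhos, K3PO4, THF/H2O, 65 °C
Reagents that add atoms: none
Why: Anti-Markovnikov hydroboration of the styrene followed by B-alkyl Suzuki–Miyaura coupling; the electron-rich biarylphosphine lets zerovalent palladium insert into the aryl chloride and aqueous phosphate activates the borane. Hydroboration is finished with 15 in slight excess before 14 is added, so no B–H reaches the prenyl or chromene alkenes.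

Step 8
Reactants: 17 tert-butyl(4-{2-[2,2-dimethyl-7-(3-methylbut-2-enyloxy)-2H-chromen-5-yl]ethyl}phenoxy)dimethylsilane
Product: 18 4-{2-[2,2-dimethyl-7-(3-methylbut-2-enyloxy)-2H-chromen-5-yl]ethyl}phenol
Conditions: Bu4NF, THF, 0 °C; aqueous work-up
Reagents that add atoms: none
Why: Fluoride-mediated cleavage of an aryl silyl ether, driven by Si–F bond formation; the conditions are neutral to the C3=C4 alkene and the prenyl ether.

## Compound list

1 | 4-(benzyloxy)phenol | Oc1ccc(OCc2ccccc2)cc1 | starting material
2 | 4-(benzyloxy)-2-chlorophenol | Oc1ccc(OCc2ccccc2)cc1Cl | intermediate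
3 | 4-(benzyloxy)-2-bromo-6-chlorophenol | Oc1c(Cl)cc(OCc2ccccc2)cc1Br | intermediate
4 | [4-(benzyloxy)-2-bromo-6-chlorophenoxy]trimethylsilane (not isolated) | C[Si](C)(C)Oc1c(Cl)cc(OCc2ccccc2)cc1Br | intermediate
5 | lithium 4-(benzyloxy)-2-chloro-6-(trimethylsilyl)phenoxide (not isolated) | [Li+].[O-]c1c(Cl)cc(OCc2ccccc2)cc1[Si](C)(C)C | intermediate
6 | 4-(benzyloxy)-2-chloro-6-(trimethylsilyl)phenyl trifluoromethanesulfonate | C[Si](C)(C)c1cc(OCc2ccccc2)cc(Cl)c1OS(=O)(=O)C(F)(F)F | intermediate
7 | 2-chloro-4-hydroxy-6-(trimethylsilyl)phenyl trifluoromethanesulfonate | C[Si](C)(C)c1cc(O)cc(Cl)c1OS(=O)(=O)C(F)(F)F | intermediate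
8 | 1-bromo-3-methylbut-2-ene | CC(C)=CCBr | starting material
9 | 2-chloro-4-(3-methylbut-2-enyloxy)-6-(trimethylsilyl)phenyl trifluoromethanesulfonate | CC(C)=CCOc1cc(Cl)c(OS(=O)(=O)C(F)(F)F)c([Si](C)(C)C)c1 | intermediate
10 | 3-methylbut-2-enal | CC(C)=CC=O | starting material
11 | 3-chloro-5-(3-methylbut-2-enyloxy)benzyne (1,2-didehydrobenzene; not isolated) | CC(C)=CCOC1=CC#CC(Cl)=C1 | intermediate
12 | 3-chloro-2-(2-methylprop-1-enyl)-5-(3-methylbut-2-enyloxy)-2H-benzoxete (racemic; not isolated) | CC(C)=CCOc1cc(Cl)c2C(C=C(C)C)Oc2c1 | intermediate
13 | (6E)-5-chloro-6-(3-methylbut-2-enylidene)-3-(3-methylbut-2-enyloxy)cyclohexa-2,4-dien-1-one (propenyl arm on the carbonyl side; not isolated) | CC(C)=C/C=C1\C(=O)C=C(OCC=C(C)C)C=C1Cl | intermediate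
14 | 5-chloro-2,2-dimethyl-7-(3-methylbut-2-enyloxy)-2H-chromene | CC(C)=CCOc1cc(Cl)c2C=CC(C)(C)Oc2c1 | intermediate
15 | 4-(tert-butyldimethylsilyloxy)styrene | C=Cc1ccc(O[Si](C)(C)C(C)(C)C)cc1 | starting material
16 | 9-{2-[4-(tert-butyldimethylsilyloxy)phenyl]ethyl}-9-borabicyclo[3.3.1]nonane (not isolated) | CC(C)(C)[Si](C)(C)Oc1ccc(CCB2C3CCCC2CCC3)cc1 | intermediate
17 | tert-butyl(4-{2-[2,2-dimethyl-7-(3-methylbut-2-enyloxy)-2H-chromen-5-yl]ethyl}phenoxy)dimethylsilane | CC(C)=CCOc1cc(CCc2ccc(O[Si](C)(C)C(C)(C)C)cc2)c2C=CC(C)(C)Oc2c1 | intermediate
18 | 4-{2-[2,2-dimethyl-7-(3-methylbut-2-enyloxy)-2H-chromen-5-yl]ethyl}phenol | CC(C)=CCOc1cc(CCc2ccc(O)cc2)c2c(c1)OC(C)(C)C=C2 | target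

## Step count and least certain steps

Total step count: 8. Longest linear sequence: 8 steps (1 to 18); 8, 10 and 15 enter as purchased materials.

Step 6 (key step). The aryne may be consumed by ene reaction or [2+2] addition with the electron-rich prenyl alkenes, the quinone methide may be intercepted by a second aryne, or regiocontrol in the carbonyl addition may be incomplete. The cause is that an aldehyde oxygen is only a moderate nucleophile toward an indiscriminate aryne. Fallback, from 9 back to 14:
- The aryne is generated with CsF in N,N-dimethylformamide as solvent, so the formamide carbonyl, in vast excess, undergoes the same chlorine-directed addition. Aqueous work-up should give 2-chloro-6-hydroxy-4-(3-methylbut-2-enyloxy)benzaldehyde F1.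
- Addition of 2-methylprop-1-enylmagnesium bromide (two equivalents, THF, 0 °C) should give racemic 3-chloro-2-(1-hydroxy-3-methylbut-2-enyl)-5-(3-methylbut-2-enyloxy)phenol F2.
- Warming F2 in toluene expels water to regenerate 13, which closes to 14.
- Both stages are known reaction types: aryne insertion into formamides to give salicylaldehydes, and dehydration of ortho-hydroxybenzyl alcohols to quinone methides.

Step 4. Ipso-protodesilylation or borodesilylation of the C–Si bond may compete, or cleavage of the electron-poor benzyl ether may be sluggish, because BCl3 and the HCl it releases are also electrophiles toward arylsilanes. Fallback, from 3 back to 9, with silicon introduced only after the benzyl group is gone: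
- BCl3 and pentamethylbenzene convert 3 into 2-bromo-6-chlorobenzene-1,4-diol F3.
- The dianion of F3 (NaH, two equivalents, DMF, 0 °C) is alkylated with one equivalent of 8 at the unhindered, more basic C4 oxygen, giving 2-bromo-6-chloro-4-(3-methylbut-2-enyloxy)phenol F4.
- The sequence of step 3 (HMDS; n-BuLi at −78 °C; Tf2O) then passes through [2-bromo-6-chloro-4-(3-methylbut-2-enyloxy)phenoxy]trimethylsilane F5 and lithium 2-chloro-4-(3-methylbut-2-enyloxy)-6-(trimethylsilyl)phenoxide F6 to 9.

Step 7. Oxidative addition into the ortho-substituted aryl chloride may be slow, letting protodeboronation or β-hydride elimination of the alkylborane compete. Zerovalent palladium may also ionise the prenyl ether under hot aqueous base. Early loss of the silyl group under the basic conditions would be harmless, since it only anticipates step 8. Fallback, from 14 back to 17, by a base-free and water-free Negishi coupling: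
- Purchasable [4-(2-bromoethyl)phenoxy](tert-butyl)dimethylsilane F7 is converted with zinc dust and LiCl in THF into {2-[4-(tert-butyldimethylsilyloxy)phenyl]ethyl}zinc bromide F8.
- F8 is coupled with 14 using Pd(OAc)2 and SPhos in THF at 50 to 60 °C.

Step 5. The phenoxide or carbonate may trigger the silyl triflate, or the triflyl group may be transferred to the phenoxide, because 7 carries its own latent leaving groups. Fallback, from 7 back to 9: Mitsunobu condensation with 3-methylbut-2-en-1-ol, triphenylphosphine and diisopropyl azodicarboxylate in THF at 0 °C. This replaces phenoxide alkylation by a redox condensation in which no free base is present, and it creates no new intermediate.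

## Further compounds

F1 | step 6 | 2-chloro-6-hydroxy-4-(3-methylbut-2-enyloxy)benzaldehyde | O=Cc1c(Cl)cc(OCC=C(C)C)cc1O
F2 | step 6 | 3-chloro-2-(1-hydroxy-3-methylbut-2-enyl)-5-(3-methylbut-2-enyloxy)phenol (racemic) | CC(C)=CC(O)c1c(Cl)cc(OCC=C(C)C)cc1O
F3 | step 4 | 2-bromo-6-chlorobenzene-1,4-diol | Oc1cc(Cl)c(O)c(Br)c1
F4 | step 4 | 2-bromo-6-chloro-4-(3-methylbut-2-enyloxy)phenol | CC(C)=CCOc1cc(Cl)c(O)c(Br)c1
F5 | step 4 | [2-bromo-6-chloro-4-(3-methylbut-2-enyloxy)phenoxy]trimethylsilane | C[Si](C)(C)Oc1c(Cl)cc(OCC=C(C)C)cc1Br
F6 | step 4 | lithium 2-chloro-4-(3-methylbut-2-enyloxy)-6-(trimethylsilyl)phenoxide | [Li+].[O-]c1c(Cl)cc(OCC=C(C)C)cc1[Si](C)(C)C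
F7 | step 7 | [4-(2-bromoethyl)phenoxy](tert-butyl)dimethylsilane | BrCCc1ccc(O[Si](C)(C)C(C)(C)C)cc1
F8 | step 7 | {2-[4-(tert-butyldimethylsilyloxy)phenyl]ethyl}zinc bromide | Br[Zn]CCc1ccc(O[Si](C)(C)C(C)(C)C)cc1
F0 | step 5 | none | none
A1 | alternative 1 | 1-iodo-2,4-bis(methoxymethoxy)benzene | COCOc1ccc(I)c(OCOC)c1
A2 | alternative 1 | 4-(triisopropylsilyloxy)phenethyl bromide | BrCCc1ccc(O[Si](C(C)C)(C(C)C)C(C)C)cc1
A3 | alternative 1 | 2-methylbut-3-en-2-ol | C=CC(C)(C)O
A4 | alternative 1 | (E)-4-{2,4-bis(methoxymethoxy)-6-[2-(4-triisopropylsilyloxyphenyl)ethyl]phenyl}-2-methylbut-3-en-2-ol | COCOc1cc(OCOC)c(/C=C/C(C)(C)O)c(CCc2ccc(O[Si](C(C)C)(C(C)C)C(C)C)cc2)c1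
A5 | alternative 2 | (E)-6-[4-(benzyloxy)phenyl]hex-3-en-2-one | CC(=O)/C=C/CCc1ccc(OCc2ccccc2)cc1
A6 | alternative 2 | dimethyl malonate | COC(=O)CC(=O)OC
A7 | alternative 2 | methyl 2-{2-[4-(benzyloxy)phenyl]ethyl}-4,6-dioxocyclohexane-1-carboxylate (racemic, enolised) | COC(=O)C1C(CCc2ccc(OCc3ccccc3)cc2)CC(=O)CC1=O
A8 | alternative 3 | 1-methoxy-1,3-bis(trimethylsilyloxy)buta-1,3-diene | COC(O[Si](C)(C)C)=CC(=C)O[Si](C)(C)C
A9 | alternative 3 | 2-methyl-8-[4-(triisopropylsilyloxy)phenyl]oct-2-en-5-yn-4-one | CC(C)=CC(=O)C#CCCc1ccc(O[Si](C(C)C)(C(C)C)C(C)C)cc1
A10 | alternative 3 | 7-hydroxy-2,2-dimethyl-5-{2-[4-(triisopropylsilyloxy)phenyl]ethyl}chroman-4-one | CC1(C)CC(=O)c2c(CCc3ccc(O[Si](C(C)C)(C(C)C)C(C)C)cc3)cc(O)cc2O1
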